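**Retrosynthetic overview**
- The target is reached from its 2'-O-methyl ether with ring A protected as bis(methoxymethyl) ether, by chelation-controlled O-demethylation and then acetal removal.
- The strategy rests on ring B being a 4-acylresorcinol: the ketone sits on C1' and oxygen on C2' and C4'. Ring B is cut at C1'–C2' and C5'–C6' into a terminal ynone (gives C1', C6' and the ketone) and 1,1-dimethoxy-3-(trimethylsilyloxy)buta-1,3-diene (gives C2'–C5' with both oxygens).
- The ynone comes from the ring A arylacetaldehyde by ethynyl addition and oxidation. The arylacetaldehyde comes from the benzaldehyde by methylenation, anti-Markovnikov hydroboration and oxidation.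
- Ring A is bought as 2,4,6-trihydroxybenzaldehyde. Bis-protection leaves the chelated hydroxyl free; its 1,1-dimethylallyl ether undergoes Claisen rearrangement to put prenyl on C3, and O-methylation follows.
- Ring B is the only ring formed.

Key step: step 12

Assumption: 4,4-dimethoxybut-3-en-2-one and 3-chloro-3-methylbut-1-yne are treated as purchasable; ring A is numbered from the carbon that bears the two-carbon chain (C1; OMe on C2, prenyl on C3, oxygen on C4 and C6) and ring B positions carry primes.

**Step 1**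
Reactants: 1 2,4,6-trihydroxybenzaldehyde
Product: 2 2-hydroxy-4,6-bis(methoxymethoxy)benzaldehyde
Conditions: MOMCl (2.1 equiv), iPr2NEt, CH2Cl2, 0 → 25 °C
Reagents that add atoms: chloromethyl methyl ether, COCCl
Why: Williamson-type O-alkylation should stop at the 4,6-bis(acetal) because, once one ortho hydroxyl is etherified, the remaining one is locked in a hydrogen bond to the aldehyde and is the least nucleophilic.

**Step 2**
Reactants: 2 2-hydroxy-4,6-bis(methoxymethoxy)benzaldehyde; 3 3-chloro-3-methylbut-1-yne
Product: 4 4,6-bis(methoxymethoxy)-2-[(2-methylbut-3-yn-2-yl)oxy]benzaldehyde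
Conditions: DBU, CuCl2·2H2O (cat.), MeCN, 0 → 25 °C
Reagents that add atoms: none
Why: Copper-catalysed propargylic etherification, in which the DBU phenoxide of 2 (acidified by the ortho formyl group) should capture the copper acetylide species formed from tertiary chloride 3 at its tertiary carbon, the C2 hydroxyl being the only free one.

**Step 3**
Reactants: 4 4,6-bis(methoxymethoxy)-2-[(2-methylbut-3-yn-2-yl)oxy]benzaldehyde
Product: 5 4,6-bis(methoxymethoxy)-2-[(2-methylbut-3-en-2-yl)oxy]benzaldehyde
Conditions: H2 (1 atm), Pd/CaCO3 poisoned with Pb(OAc)2, quinoline, EtOAc, 25 °C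
Reagents that add atoms: none
Why: Lindlar semi-hydrogenation should stop at the terminal alkene on the poisoned catalyst and leave the aldehyde and the acetals alone.

**Step 4**
Reactants: 5 4,6-bis(methoxymethoxy)-2-[(2-methylbut-3-en-2-yl)oxy]benzaldehyde
Product: 7 2-hydroxy-4,6-bis(methoxymethoxy)-3-(3-methylbut-2-en-1-yl)benzaldehyde, via dienone tautomer 6 (not isolated)
Conditions: PhMe, 110 °C (sealed tube)
Reagents that add atoms: none
Why: Aromatic Claisen [3,3] rearrangement delivers the allyl unit with allylic transposition to the only free ortho carbon (C3, since C1 carries the formyl group), so the tertiary ether becomes a linear prenyl group, and dienone 6 tautomerizes to the hydrogen-bonded phenol.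

**Step 5**
Reactants: 7 2-hydroxy-4,6-bis(methoxymethoxy)-3-(3-methylbut-2-en-1-yl)benzaldehyde
Product: 8 2-methoxy-4,6-bis(methoxymethoxy)-3-(3-methylbut-2-en-1-yl)benzaldehyde
Conditions: MeI, K2CO3, DMF, 25 → 40 °C
Reagents that add atoms: iodomethane, CI
Why: Williamson O-methylation of the only free phenol, in which carbonate in DMF breaks the hydrogen bond to the aldehyde and the small electrophile tolerates the two ortho substituents.

**Step 6**
Reactants: 8 2-methoxy-4,6-bis(methoxymethoxy)-3-(3-methylbut-2-en-1-yl)benzaldehyde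
Product: 9 1-ethenyl-2-methoxy-4,6-bis(methoxymethoxy)-3-(3-methylbut-2-en-1-yl)benzene
Conditions: Ph3PCH3Br, KOtBu, THF, 0 → 25 °C
Reagents that add atoms: methyltriphenylphosphonium bromide, C[P+](c1ccccc1)(c1ccccc1)c1ccccc1.[Br-]
Why: Wittig methylenation of a non-enolizable benzaldehyde, which is reliable even with two ortho substituents.

**Step 7**
Reactants: 9 1-ethenyl-2-methoxy-4,6-bis(methoxymethoxy)-3-(3-methylbut-2-en-1-yl)benzene
Product: 11 2-[2-methoxy-4,6-bis(methoxymethoxy)-3-(3-methylbut-2-en-1-yl)phenyl]ethan-1-ol, via B-alkyl-9-borabicyclo[3.3.1]nonane 10 (not isolated)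
Conditions: 9-BBN (1.2 equiv), THF, 0 → 25 °C; then 3 M aq. NaOH, 30% H2O2, 0 °C
Reagents that add atoms: hydrogen peroxide, OO (the oxygen of 11); 9-borabicyclo[3.3.1]nonane, B1C2CCCC1CCC2 (boron and carbocycle of 10 only)
Why: Hydroboration–oxidation, in which the bulky borane should add boron to the terminal carbon of the monosubstituted vinyl group far faster than to the trisubstituted prenyl alkene, and alkaline peroxide replaces boron by hydroxyl to give the anti-Markovnikov primary alcohol.

**Step 8**
Reactants: 11 2-[2-methoxy-4,6-bis(methoxymethoxy)-3-(3-methylbut-2-en-1-yl)phenyl]ethan-1-ol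
Product: 12 2-[2-methoxy-4,6-bis(methoxymethoxy)-3-(3-methylbut-2-en-1-yl)phenyl]acetaldehyde
Conditions: Dess–Martin periodinane, CH2Cl2, 0 → 25 °C
Reagents that add atoms: none
Why: Dess–Martin oxidation takes a primary alcohol to the aldehyde under near-neutral conditions without over-oxidation, and the aldehyde is used crude because arylacetaldehydes enolize and self-condense on standing.

**Step 9**
Reactants: 12 2-[2-methoxy-4,6-bis(methoxymethoxy)-3-(3-methylbut-2-en-1-yl)phenyl]acetaldehyde
Product: 13 1-[2-methoxy-4,6-bis(methoxymethoxy)-3-(3-methylbut-2-en-1-yl)phenyl]but-3-yn-2-ol (racemic)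
Conditions: HC≡CMgBr (0.5 M in THF), THF, −78 → 0 °C; then aq. NH4Cl
Reagents that add atoms: ethynylmagnesium bromide, C#C[Mg]Br
Why: Grignard 1,2-addition, in which the weakly basic acetylide should add to the aldehyde faster than it enolizes it at low temperature, and the new carbinol centre is formed racemic and is erased in step 10.

**Step 10**
Reactants: 13 1-[2-methoxy-4,6-bis(methoxymethoxy)-3-(3-methylbut-2-en-1-yl)phenyl]but-3-yn-2-ol
Product: 14 1-[2-methoxy-4,6-bis(methoxymethoxy)-3-(3-methylbut-2-en-1-yl)phenyl]but-3-yn-2-one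
Conditions: Dess–Martin periodinane, CH2Cl2, 0 °C
Reagents that add atoms: none
Why: Dess–Martin oxidation of a secondary propargylic alcohol to the terminal ynone under non-basic conditions that avoid conjugate addition to the product.

**Step 11**
Reactants: 15 4,4-dimethoxybut-3-en-2-one
Product: 16 1,1-dimethoxy-3-(trimethylsilyloxy)buta-1,3-diene
Conditions: LiN(iPr)2, THF, −78 °C; then Me3SiCl, −78 → 0 °C; pentane, filtration, distillation
Reagents that add atoms: chlorotrimethylsilane, C[Si](C)(C)Cl
Why: Kinetic deprotonation of the methyl ketone (the β-carbon is deactivated toward conjugate addition by its two methoxy groups) and O-silylation of the lithium enolate give the 2-silyloxydiene (silyl enol ether formation).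

**Step 12**
Reactants: 14 1-[2-methoxy-4,6-bis(methoxymethoxy)-3-(3-methylbut-2-en-1-yl)phenyl]but-3-yn-2-one; 16 1,1-dimethoxy-3-(trimethylsilyloxy)buta-1,3-diene
Product: 19 1-(4-hydroxy-2-methoxyphenyl)-2-[2-methoxy-4,6-bis(methoxymethoxy)-3-(3-methylbut-2-en-1-yl)phenyl]ethan-1-one, via cyclohexa-1,4-diene cycloadduct 17 (not isolated), via aryl trimethylsilyl ether 18 (not isolated)
Conditions: 16 (2 equiv), PhMe, 25 → 80 °C; then K2CO3 (cat.), MeOH, 0 °C
Reagents that add atoms: none
Why: The electron-rich diene 16 and the electron-poor alkyne of 14 combine in a normal-demand, strongly asynchronous Diels–Alder reaction in which the unsubstituted CH2 terminus of the silyl enol ether bonds first to the terminal alkyne carbon (C5'–C6') and the ketene acetal carbon then bonds to the carbon next to the ketone (C1'–C2'). Ring B is thus closed as a six-membered carbocycle by an intermolecular (4+2) cycloaddition that gives cyclohexa-1,4-diene 17, which aromatizes to silyl ether 18 by loss of methanol from the ketal carbon and the ring CH2, and methanolysis then frees the C4' phenol. The closest known reaction type is the cycloaddition of 1,1-dialkoxy-3-silyloxybutadienes to acetylenic esters and ketones, which gives resorcinol monoalkyl ethers after elimination. No stereocentre is formed. The step needs regioselectivity, secured by the match of the most nucleophilic diene carbon with the unhindered β-carbon of the ynone so that methoxy ends up ortho and hydroxyl para to the acyl group, and chemoselectivity, which follows from neutral thermal conditions that leave the prenyl alkene, the two acetals and the ring A methyl ether untouched.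

**Step 13**
Reactants: 19 1-(4-hydroxy-2-methoxyphenyl)-2-[2-methoxy-4,6-bis(methoxymethoxy)-3-(3-methylbut-2-en-1-yl)phenyl]ethan-1-one
Product: 20 1-(2,4-dihydroxyphenyl)-2-[2-methoxy-4,6-bis(methoxymethoxy)-3-(3-methylbut-2-en-1-yl)phenyl]ethan-1-one
Conditions: MgI2·OEt2 (3 equiv), PhMe, 60 °C; then aq. Na2S2O3, NH4Cl
Reagents that add atoms: none
Why: Chelation-controlled ether cleavage, in which magnesium binds the ketone oxygen and the C2' methoxy oxygen in a six-membered chelate and iodide removes the methyl group by SN2, whereas the ring A methoxy group cannot form such a chelate, and any acetal lost here is of no consequence because step 14 removes both.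

**Step 14**
Reactants: 20 1-(2,4-dihydroxyphenyl)-2-[2-methoxy-4,6-bis(methoxymethoxy)-3-(3-methylbut-2-en-1-yl)phenyl]ethan-1-one
Product: 21 glicophenone, 1-(2,4-dihydroxyphenyl)-2-[4,6-dihydroxy-2-methoxy-3-(3-methylbut-2-en-1-yl)phenyl]ethan-1-one
Conditions: HCl (1 M in MeOH/H2O), 25 °C, monitored and stopped at full conversion
Reagents that add atoms: none
Why: Acid-catalysed acetal exchange with methanol removes both methoxymethyl groups as dimethoxymethane at room temperature, conditions mild enough that the prenyl group should not cyclize onto the C4 hydroxyl and the C6 hydroxyl should not condense with the ketone.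

**Compound list**
1 | 2,4,6-trihydroxybenzaldehyde | O=Cc1c(O)cc(O)cc1O | starting material
2 | 2-hydroxy-4,6-bis(methoxymethoxy)benzaldehyde | O=Cc1c(O)cc(OCOC)cc1OCOC | intermediate
3 | 3-chloro-3-methylbut-1-yne | CC(C)(Cl)C#C | starting material
4 | 4,6-bis(methoxymethoxy)-2-[(2-methylbut-3-yn-2-yl)oxy]benzaldehyde | O=Cc1c(OC(C)(C)C#C)cc(OCOC)cc1OCOC | intermediate
5 | 4,6-bis(methoxymethoxy)-2-[(2-methylbut-3-en-2-yl)oxy]benzaldehyde | O=Cc1c(OC(C)(C)C=C)cc(OCOC)cc1OCOC | intermediate
6 | 2,4-bis(methoxymethoxy)-5-(3-methylbut-2-en-1-yl)-6-oxocyclohexa-1,3-diene-1-carbaldehyde (racemic, dienone tautomer of 7) | O=CC1=C(OCOC)C=C(OCOC)C(CC=C(C)C)C1=O | intermediate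
7 | 2-hydroxy-4,6-bis(methoxymethoxy)-3-(3-methylbut-2-en-1-yl)benzaldehyde | O=Cc1c(O)c(CC=C(C)C)c(OCOC)cc1OCOC | intermediate
8 | 2-methoxy-4,6-bis(methoxymethoxy)-3-(3-methylbut-2-en-1-yl)benzaldehyde | COc1c(CC=C(C)C)c(OCOC)cc(OCOC)c1C=O | intermediate
9 | 1-ethenyl-2-methoxy-4,6-bis(methoxymethoxy)-3-(3-methylbut-2-en-1-yl)benzene | COc1c(CC=C(C)C)c(OCOC)cc(OCOC)c1C=C | intermediate
10 | 9-{2-[2-methoxy-4,6-bis(methoxymethoxy)-3-(3-methylbut-2-en-1-yl)phenyl]ethyl}-9-borabicyclo[3.3.1]nonane | COc1c(CC=C(C)C)c(OCOC)cc(OCOC)c1CCB1C2CCCC1CCC2 | intermediate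
11 | 2-[2-methoxy-4,6-bis(methoxymethoxy)-3-(3-methylbut-2-en-1-yl)phenyl]ethan-1-ol | COc1c(CC=C(C)C)c(OCOC)cc(OCOC)c1CCO | intermediate
12 | 2-[2-methoxy-4,6-bis(methoxymethoxy)-3-(3-methylbut-2-en-1-yl)phenyl]acetaldehyde | COc1c(CC=C(C)C)c(OCOC)cc(OCOC)c1CC=O | intermediate
13 | 1-[2-methoxy-4,6-bis(methoxymethoxy)-3-(3-methylbut-2-en-1-yl)phenyl]but-3-yn-2-ol (racemic) | COc1c(CC=C(C)C)c(OCOC)cc(OCOC)c1CC(O)C#C | intermediate
14 | 1-[2-methoxy-4,6-bis(methoxymethoxy)-3-(3-methylbut-2-en-1-yl)phenyl]but-3-yn-2-one | COc1c(CC=C(C)C)c(OCOC)cc(OCOC)c1CC(=O)C#C | intermediate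
15 | 4,4-dimethoxybut-3-en-2-one | CC(=O)C=C(OC)OC | starting material
16 | 1,1-dimethoxy-3-(trimethylsilyloxy)buta-1,3-diene | COC(OC)=CC(=C)O[Si](C)(C)C | intermediate
17 | 1-[6,6-dimethoxy-4-(trimethylsilyloxy)cyclohexa-1,4-dien-1-yl]-2-[2-methoxy-4,6-bis(methoxymethoxy)-3-(3-methylbut-2-en-1-yl)phenyl]ethan-1-one | COc1c(CC=C(C)C)c(OCOC)cc(OCOC)c1CC(=O)C1=CCC(O[Si](C)(C)C)=CC1(OC)OC | intermediate
18 | 1-[2-methoxy-4-(trimethylsilyloxy)phenyl]-2-[2-methoxy-4,6-bis(methoxymethoxy)-3-(3-methylbut-2-en-1-yl)phenyl]ethan-1-one | COc1cc(O[Si](C)(C)C)ccc1C(=O)Cc1c(OC)c(CC=C(C)C)c(OCOC)cc1OCOC | intermediate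
19 | 1-(4-hydroxy-2-methoxyphenyl)-2-[2-methoxy-4,6-bis(methoxymethoxy)-3-(3-methylbut-2-en-1-yl)phenyl]ethan-1-one | COc1cc(O)ccc1C(=O)Cc1c(OC)c(CC=C(C)C)c(OCOC)cc1OCOC | intermediate
20 | 1-(2,4-dihydroxyphenyl)-2-[2-methoxy-4,6-bis(methoxymethoxy)-3-(3-methylbut-2-en-1-yl)phenyl]ethan-1-one | COc1c(CC=C(C)C)c(OCOC)cc(OCOC)c1CC(=O)c1ccc(O)cc1O | intermediate
21 | glicophenone | COc1c(CC=C(C)C)c(O)cc(O)c1CC(=O)c1ccc(O)cc1O | target

**Step count**
Total: 14 steps. Longest linear sequence: 13 steps (steps 1–10 and 12–14, from compound 1); step 11 is a one-step side branch.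

**Steps most likely to fail**

1. Step 12 (key cycloaddition). The terminal ynone may oligomerize or be consumed by conjugate addition that does not go on to ring closure, or the acid-sensitive diene may be hydrolysed before it reacts. The fallback brings ring B in preformed and sets out from aldehyde 12. Commercial 4-bromo-3-methoxyphenol is silylated (tBuMe2SiCl, imidazole, DMF) to (4-bromo-3-methoxyphenoxy)(tert-butyl)dimethylsilane F1. Bromine–lithium exchange (n-BuLi, THF, −78 °C) and addition to 12 should give the carbinol 1-[4-(tert-butyldimethylsilyloxy)-2-methoxyphenyl]-2-[2-methoxy-4,6-bis(methoxymethoxy)-3-(3-methylbut-2-en-1-yl)phenyl]ethan-1-ol F2. Dess–Martin oxidation gives the ketone 1-[4-(tert-butyldimethylsilyloxy)-2-methoxyphenyl]-2-[2-methoxy-4,6-bis(methoxymethoxy)-3-(3-methylbut-2-en-1-yl)phenyl]ethan-1-one F3. Bu4NF buffered with AcOH in THF at 0 °C removes the silyl group, and the route is rejoined at compound 19.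

2. Step 2 (tertiary propargyl ether on the chelated phenol). The hydrogen-bonded, ortho-substituted phenoxide may be too poor a nucleophile, so that elimination of the chloride to the enyne and recovery of 2 dominate. The fallback is a Tsuji–Trost-type decarboxylative allylic etherification that sets out from compound 2. With tert-butyl 2-methylbut-3-en-2-yl carbonate and the zerovalent palladium complex Pd(PPh3)4 in THF at 0 °C, the phenoxide should attack the more substituted terminus of the 1,1-dimethylallyl palladium intermediate. This gives the 1,1-dimethylallyl ether directly, so compound 4 and step 3 are bypassed and the route is rejoined at compound 5. It makes no compound outside the list (F0).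

3. Step 13 (selective O-demethylation). The magnesium may be sequestered by the phenoxide and the acetal oxygens so that the demethylation stalls, and forcing it may bring iodide or adventitious acid onto the acetals and the prenyl alkene. The fallback avoids a ring B methyl ether altogether and sets out from aldehyde 12. Commercial 4-bromoresorcinol is bis-protected (MOMCl, iPr2NEt, CH2Cl2) to 1-bromo-2,4-bis(methoxymethoxy)benzene F4. Bromine–lithium exchange (n-BuLi, THF, −78 °C) and addition to 12 should give the carbinol 1-[2,4-bis(methoxymethoxy)phenyl]-2-[2-methoxy-4,6-bis(methoxymethoxy)-3-(3-methylbut-2-en-1-yl)phenyl]ethan-1-ol F5. Dess–Martin oxidation gives the ketone 1-[2,4-bis(methoxymethoxy)phenyl]-2-[2-methoxy-4,6-bis(methoxymethoxy)-3-(3-methylbut-2-en-1-yl)phenyl]ethan-1-one F6. The conditions of step 14 then remove all four acetals, and the route is rejoined at compound 21.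

**Further compounds**
F1 | step 12 | (4-bromo-3-methoxyphenoxy)(tert-butyl)dimethylsilane | COc1cc(O[Si](C)(C)C(C)(C)C)ccc1Br
F2 | step 12 | 1-[4-(tert-butyldimethylsilyloxy)-2-methoxyphenyl]-2-[2-methoxy-4,6-bis(methoxymethoxy)-3-(3-methylbut-2-en-1-yl)phenyl]ethan-1-ol (racemic) | COc1cc(O[Si](C)(C)C(C)(C)C)ccc1C(O)Cc1c(OC)c(CC=C(C)C)c(OCOC)cc1OCOC
F3 | step 12 | 1-[4-(tert-butyldimethylsilyloxy)-2-methoxyphenyl]-2-[2-methoxy-4,6-bis(methoxymethoxy)-3-(3-methylbut-2-en-1-yl)phenyl]ethan-1-one | COc1cc(O[Si](C)(C)C(C)(C)C)ccc1C(=O)Cc1c(OC)c(CC=C(C)C)c(OCOC)cc1OCOC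
F0 | step 2 | none | none
F4 | step 13 | 1-bromo-2,4-bis(methoxymethoxy)benzene | COCOc1ccc(Br)c(OCOC)c1
F5 | step 13 | 1-[2,4-bis(methoxymethoxy)phenyl]-2-[2-methoxy-4,6-bis(methoxymethoxy)-3-(3-methylbut-2-en-1-yl)phenyl]ethan-1-ol (racemic) | COCOc1ccc(C(O)Cc2c(OC)c(CC=C(C)C)c(OCOC)cc2OCOC)c(OCOC)c1
F6 | step 13 | 1-[2,4-bis(methoxymethoxy)phenyl]-2-[2-methoxy-4,6-bis(methoxymethoxy)-3-(3-methylbut-2-en-1-yl)phenyl]ethan-1-one | COCOc1ccc(C(=O)Cc2c(OC)c(CC=C(C)C)c(OCOC)cc2OCOC)c(OCOC)c1
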